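**Strategy.** Ring C is disconnected at C2–C3 and C4–C4a. The key step is an oxa-Povarov [4+2] annulation with inverted polarity: the aryloxymethyl cation released from a pivaloyloxymethyl ether on O1 of ring A (C2=O1–C8a=C4a, a cationic 2-oxadiene) meets the (E)-enol ether of the ring B arylacetaldehyde, which carries a (1S,2R)-2-phenylcyclohexyl auxiliary on oxygen. C3 adds to C2 on its unshielded face, setting the only stereocentre, and C4a, the ring A carbon between O1 and the 5-methoxy group, closes onto the C4 oxocarbenium ion. The step exploits the nucleophilic C4a–H beside the O1 aryl ether of ring A. Ionic hydrogenation in the same flask then removes the auxiliary oxygen from C4.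

Key step: step 9

Assumption: atom and ring labels are those of the isoflavan skeleton (ring A = benzo ring with O1, C4a, C5–C8, C8a; ring C = pyran ring with C2, C3, C4; ring B = 3-aryl group), the target is 3R, and the sense of auxiliary induction follows the s-trans enol ether model (the enantiomeric alcohol is equally available should the sense prove opposite).

Step 1
Reactants: 1 5-methoxybenzene-1,3-diol
Product: 2 1-methoxy-3,5-bis(triisopropylsilyloxy)benzene
Conditions: TIPSCl (2.4 equiv), imidazole, DMF, rt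
Reagents that add atoms: chlorotriisopropylsilane, CC(C)[Si](Cl)(C(C)C)C(C)C
Why: Imidazole-promoted silyl ether formation at both phenols; the two bulky groups later steer the bromination and the ring closure.

Step 2
Reactants: 2 1-methoxy-3,5-bis(triisopropylsilyloxy)benzene
Product: 3 2-bromo-1-methoxy-3,5-bis(triisopropylsilyloxy)benzene
Conditions: NBS (1.0 equiv), MeCN, −20 → 0 °C
Reagents that add atoms: N-bromosuccinimide, O=C1CCC(=O)N1Br
Why: Electrophilic aromatic bromination: the three free positions are electronically alike and the one between the two TIPSO groups is blocked, so bromine should enter next to the small methoxy group (two equivalent sites).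

Step 3
Reactants: 3 2-bromo-1-methoxy-3,5-bis(triisopropylsilyloxy)benzene
Product: 5 1-methoxy-2-(3-methylbut-2-en-1-yl)-3,5-bis(triisopropylsilyloxy)benzene, via aryllithium 4 (not isolated)
Conditions: n-BuLi, THF, −78 °C; CuBr·SMe2 (0.2 equiv), prenyl bromide, −78 → −20 °C
Reagents that add atoms: prenyl bromide (1-bromo-3-methylbut-2-ene), CC(C)=CCBr
Why: Bromine–lithium exchange followed by copper-mediated SN2 allylation should place the prenyl group between OMe and OTIPS, the low temperature suppressing 1,3 O→C silyl migration (retro-Brook rearrangement).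

Step 4
Reactants: 5 1-methoxy-2-(3-methylbut-2-en-1-yl)-3,5-bis(triisopropylsilyloxy)benzene
Product: 6 3-methoxy-4-(3-methylbut-2-en-1-yl)-5-(triisopropylsilyloxy)phenol
Conditions: TBAF (1.0 equiv), THF, −40 °C; H2O work-up
Reagents that add atoms: none
Why: Fluoride-induced desilylation is sterically controlled, so the TIPS ether para to the prenyl group (two free ortho positions) should cleave before the one shielded by the neighbouring prenyl group.

Step 5
Reactants: 6 3-methoxy-4-(3-methylbut-2-en-1-yl)-5-(triisopropylsilyloxy)phenol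
Product: 7 [3-methoxy-4-(3-methylbut-2-en-1-yl)-5-(triisopropylsilyloxy)phenoxy]methyl pivalate
Conditions: ClCH2OPiv, K2CO3, NaI (cat.), DMF, 0 °C → rt
Reagents that add atoms: chloromethyl pivalate, CC(C)(C)C(=O)OCCl
Why: Williamson O-alkylation of the phenoxide (Finkelstein-assisted) installs C2 as a formaldehyde O,O-acetal whose hindered acyloxy group resists transacylation and can later be ionised.

Step 6
Reactants: 8 4-hydroxy-2-methoxybenzaldehyde
Product: 9 2-methoxy-4-(triisopropylsilyloxy)benzaldehyde
Conditions: TIPSCl, imidazole, CH2Cl2, rt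
Reagents that add atoms: chlorotriisopropylsilane, CC(C)[Si](Cl)(C(C)C)C(C)C
Why: Standard silyl ether formation gives a phenol protecting group that tolerates chromium, copper and Lewis acid steps and leaves with fluoride at the end.

Step 7
Reactants: 9 2-methoxy-4-(triisopropylsilyloxy)benzaldehyde
Product: 10 (E)-1-(2-iodovinyl)-2-methoxy-4-(triisopropylsilyloxy)benzene
Conditions: CrCl2, CHI3, THF, 0 °C → rt
Reagents that add atoms: iodoform, IC(I)I
Why: Takai olefination: the iodo-substituted geminal dichromium reagent from CHI3 and CrCl2 adds to the aldehyde and eliminates to the (E)-vinyl iodide, the isomer strongly preferred for aryl aldehydes.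

Step 8
Reactants: 10 (E)-1-(2-iodovinyl)-2-methoxy-4-(triisopropylsilyloxy)benzene; 11 (1S,2R)-trans-2-phenylcyclohexan-1-ol
Product: 12 triisopropyl{3-methoxy-4-[(E)-2-{[(1S,2R)-2-phenylcyclohexyl]oxy}vinyl]phenoxy}silane
Conditions: CuI (10 mol %), 3,4,7,8-tetramethyl-1,10-phenanthroline (20 mol %), Cs2CO3, toluene, 80 °C
Reagents that add atoms: none
Why: Copper-catalysed Ullmann-type C–O coupling of a vinyl iodide with an alcohol proceeds with retention of alkene geometry and does not touch the carbinol stereocentres.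

Step 9
Reactants: 7 [3-methoxy-4-(3-methylbut-2-en-1-yl)-5-(triisopropylsilyloxy)phenoxy]methyl pivalate; 12 triisopropyl{3-methoxy-4-[(E)-2-{[(1S,2R)-2-phenylcyclohexyl]oxy}vinyl]phenoxy}silane
Product: 15 (3R)-5-methoxy-3-[2-methoxy-4-(triisopropylsilyloxy)phenyl]-6-(3-methylbut-2-en-1-yl)-7-(triisopropylsilyloxy)chroman, via aryloxymethyl oxocarbenium triflate 13 (not isolated), via 4-alkoxyisoflavan 14 (not isolated)
Conditions: TMSOTf (1.0 equiv), 2,6-di-tert-butyl-4-methylpyridine, CH2Cl2, −78 °C; then Et3SiH (10 equiv), BF3·OEt2, −78 → −40 °C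
Reagents that add atoms: none
Why: TMSOTf silylates the pivalate carbonyl of 7 and expels Me3SiOPiv, giving O-aryl oxocarbenium ion 13, a cationic 2-oxadiene (C2=O1–C8a=C4a); the β-carbon of enol ether 12 (future C3) adds to C2, and the C4 oxocarbenium ion so formed is captured by C4a, which is a stepwise polar [4+2] annulation. The closest known reaction type is the oxa-Povarov reaction of O-aryl oxocarbenium ions with electron-rich alkenes, run here with an enol ether so that, as in the parent Povarov reaction with vinyl ethers, the oxygen-bearing carbon becomes C4 and the aryl-bearing carbon C3. Ring C closes by a 6-exo-trig Friedel–Crafts attack of C4a on the exocyclic C4=O+ bond. C3 is set in the first bond formation by the (1S,2R) auxiliary: in the s-trans enol ether, with the carbinol C–H eclipsing the O–vinyl bond, the phenyl group covers the Re face of C3, so C2 should add to the Si face and give 3R, the π-facial control known for Lewis acid promoted polar cycloadditions of 2-phenylcyclohexyl vinyl ethers; C4 forms as an epimer mixture and is erased when BF3·OEt2/Et3SiH ionises the benzylic ether 14 and delivers hydride. The step needs attack through the β-carbon of 12 (secured by the enol oxygen), a geometrically pure (E)-alkene (the (Z) isomer would give 3S), closure at C4a and not at C8 (C8 lies under the TIPSO group, which the 6-prenyl group forces to lean over it, while C4a is flanked only by the methoxy group) and an untouched prenyl alkene (far less nucleophilic than enol ether and arene). Hydride capture at low temperature should outrun loss of H3 from the C4 cation, the only path that could scramble C3, and the hindered pyridine keeps the medium free of protic acid.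

Step 10
Reactants: 15 (3R)-5-methoxy-3-[2-methoxy-4-(triisopropylsilyloxy)phenyl]-6-(3-methylbut-2-en-1-yl)-7-(triisopropylsilyloxy)chroman
Product: 16 (3R)-3-(4-hydroxy-2-methoxyphenyl)-5-methoxy-6-(3-methylbut-2-en-1-yl)chroman-7-ol
Conditions: TBAF (2.5 equiv), THF, 0 °C → rt; H2O work-up
Reagents that add atoms: none
Why: Fluoride cleaves both aryl silyl ethers through Si–F bond formation under non-acidic conditions, so the prenyl group cannot cyclise onto O7 and C3 is not touched.

**Compound list**

1 | 5-methoxybenzene-1,3-diol | COc1cc(O)cc(O)c1 | starting material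
2 | 1-methoxy-3,5-bis(triisopropylsilyloxy)benzene | COc1cc(O[Si](C(C)C)(C(C)C)C(C)C)cc(O[Si](C(C)C)(C(C)C)C(C)C)c1 | intermediate
3 | 2-bromo-1-methoxy-3,5-bis(triisopropylsilyloxy)benzene | COc1cc(O[Si](C(C)C)(C(C)C)C(C)C)cc(O[Si](C(C)C)(C(C)C)C(C)C)c1Br | intermediate
4 | 2-lithio-1-methoxy-3,5-bis(triisopropylsilyloxy)benzene (aryllithium, not isolated) | COc1cc(O[Si](C(C)C)(C(C)C)C(C)C)cc(O[Si](C(C)C)(C(C)C)C(C)C)c1[Li] | intermediate
5 | 1-methoxy-2-(3-methylbut-2-en-1-yl)-3,5-bis(triisopropylsilyloxy)benzene | COc1cc(O[Si](C(C)C)(C(C)C)C(C)C)cc(O[Si](C(C)C)(C(C)C)C(C)C)c1CC=C(C)C | intermediate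
6 | 3-methoxy-4-(3-methylbut-2-en-1-yl)-5-(triisopropylsilyloxy)phenol | COc1cc(O)cc(O[Si](C(C)C)(C(C)C)C(C)C)c1CC=C(C)C | intermediate
7 | [3-methoxy-4-(3-methylbut-2-en-1-yl)-5-(triisopropylsilyloxy)phenoxy]methyl pivalate | COc1cc(OCOC(=O)C(C)(C)C)cc(O[Si](C(C)C)(C(C)C)C(C)C)c1CC=C(C)C | intermediate
8 | 4-hydroxy-2-methoxybenzaldehyde | COc1cc(O)ccc1C=O | starting material
9 | 2-methoxy-4-(triisopropylsilyloxy)benzaldehyde | COc1cc(O[Si](C(C)C)(C(C)C)C(C)C)ccc1C=O | intermediate
10 | (E)-1-(2-iodovinyl)-2-methoxy-4-(triisopropylsilyloxy)benzene | COc1cc(O[Si](C(C)C)(C(C)C)C(C)C)ccc1/C=C/I | intermediate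
11 | (1S,2R)-trans-2-phenylcyclohexan-1-ol | O[C@H]1CCCC[C@@H]1c1ccccc1 | starting material
12 | triisopropyl{3-methoxy-4-[(E)-2-{[(1S,2R)-2-phenylcyclohexyl]oxy}vinyl]phenoxy}silane | COc1cc(O[Si](C(C)C)(C(C)C)C(C)C)ccc1/C=C/O[C@H]1CCCC[C@@H]1c1ccccc1 | intermediate
13 | {[3-methoxy-4-(3-methylbut-2-en-1-yl)-5-(triisopropylsilyloxy)phenyl]oxonio}methylidene triflate (aryloxymethyl oxocarbenium triflate, not isolated) | C=[O+]c1cc(O[Si](C(C)C)(C(C)C)C(C)C)c(CC=C(C)C)c(OC)c1.[O-]S(=O)(=O)C(F)(F)F | intermediate
14 | (3R)-5-methoxy-3-[2-methoxy-4-(triisopropylsilyloxy)phenyl]-6-(3-methylbut-2-en-1-yl)-4-{[(1S,2R)-2-phenylcyclohexyl]oxy}-7-(triisopropylsilyloxy)chroman (C4 epimers, not isolated) | COc1cc(O[Si](C(C)C)(C(C)C)C(C)C)ccc1[C@@H]1COc2cc(O[Si](C(C)C)(C(C)C)C(C)C)c(CC=C(C)C)c(OC)c2C1O[C@H]1CCCC[C@@H]1c1ccccc1 | intermediate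
15 | (3R)-5-methoxy-3-[2-methoxy-4-(triisopropylsilyloxy)phenyl]-6-(3-methylbut-2-en-1-yl)-7-(triisopropylsilyloxy)chroman | COc1cc(O[Si](C(C)C)(C(C)C)C(C)C)ccc1[C@@H]1COc2cc(O[Si](C(C)C)(C(C)C)C(C)C)c(CC=C(C)C)c(OC)c2C1 | intermediate
16 | (3R)-3-(4-hydroxy-2-methoxyphenyl)-5-methoxy-6-(3-methylbut-2-en-1-yl)chroman-7-ol | COc1cc(O)ccc1[C@@H]1COc2cc(O)c(CC=C(C)C)c(OC)c2C1 | target

**Summary.** Total step count: 10. Longest linear sequence: 7 steps (steps 1–5, 9, 10).

**Steps most likely to fail**

1. Step 9. What may go wrong: ring closure at C8 instead of C4a; ionisation of the 4-alkoxy intermediate with loss of H3 before hydride arrives, which erodes the configuration at C3; incomplete facial control by the auxiliary. Fallback, setting out from 6 and 10 and coming back at 15: the ring is closed in the reverse polarity through an o-quinone methide, so that C4–C4a is fixed before the cycloaddition. Phenol 6 is formylated ortho to the hydroxyl on the methoxy side (MgCl2, Et3N, paraformaldehyde, MeCN, reflux) to give 2-hydroxy-6-methoxy-5-(3-methylbut-2-en-1-yl)-4-(triisopropylsilyloxy)benzaldehyde F1; any regioisomer would be separated at this small-molecule stage. F1 is converted with Boc2O and DMAP into aryl tert-butyl carbonate F2. Hydride addition to F2 (LiBH(sec-Bu)3, then MgBr2·OEt2, THF, −78 °C → rt) should trigger Boc migration and loss of tert-butyl carbonate, unveiling o-quinone methide F3. F3 is trapped in an inverse-demand hetero-Diels–Alder reaction by enol ether F4, the enantiomer of 12, made from 10 and commercial (1R,2S)-2-phenylcyclohexanol as in step 8. The enantiomeric auxiliary is needed because C3 now bonds to C4 instead of C2 on the same open face. The resulting 2-alkoxyisoflavan F5 is reduced at the acetal carbon with Et3SiH/BF3·OEt2 to give 15.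

2. Step 4. What may go wrong: poor discrimination between the two silyl ethers, giving double desilylation or cleavage of the wrong one. Fallback, setting out from 5 and coming back at 7: both silyl groups are removed (TBAF, 2.5 equiv) to give 5-methoxy-4-(3-methylbut-2-en-1-yl)benzene-1,3-diol F6. The hydroxyl para to the prenyl group, the less hindered one, is alkylated with chloromethyl pivalate (1.0 equiv, K2CO3, DMF) to give mono(pivaloyloxymethyl) ether F7, so the differentiation is made in a bond-forming step. Silylation of the remaining hindered hydroxyl (TIPSOTf, 2,6-lutidine) gives 7.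

3. Step 8. What may go wrong: sluggish C–O coupling of the hindered secondary alcohol, with competing reduction or homocoupling of the vinyl iodide. Fallback, setting out from 11 and coming back at 12: the potassium alkoxide of 11 (KH, THF) is added to trichloroethylene to give (E)-1,2-dichlorovinyl ether F8. n-BuLi (excess) then eliminates and exchanges to the lithium alkynyl ether, which is protonated to ethynyl ether F9. Sonogashira coupling (PdCl2(PPh3)2, CuI, Et3N) with 1-iodo-2-methoxy-4-(triisopropylsilyloxy)benzene F10, made from commercial 4-iodo-3-methoxyphenol and TIPSCl, gives aryl alkynyl ether F11. trans-Hydroalumination with LiAlH4 and protonolysis gives the (E)-enol ether 12.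

Further compounds
F1 | step 9 | 2-hydroxy-6-methoxy-5-(3-methylbut-2-en-1-yl)-4-(triisopropylsilyloxy)benzaldehyde | COc1c(C=O)c(O)cc(O[Si](C(C)C)(C(C)C)C(C)C)c1CC=C(C)C
F2 | step 9 | tert-butyl [2-formyl-3-methoxy-4-(3-methylbut-2-en-1-yl)-5-(triisopropylsilyloxy)phenyl] carbonate | COc1c(C=O)c(OC(=O)OC(C)(C)C)cc(O[Si](C(C)C)(C(C)C)C(C)C)c1CC=C(C)C
F3 | step 9 | 5-methoxy-6-methylidene-4-(3-methylbut-2-en-1-yl)-3-(triisopropylsilyloxy)cyclohexa-2,4-dien-1-one (o-quinone methide) | C=C1C(=O)C=C(O[Si](C(C)C)(C(C)C)C(C)C)C(CC=C(C)C)=C1OC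
F4 | step 9 | triisopropyl{3-methoxy-4-[(E)-2-{[(1R,2S)-2-phenylcyclohexyl]oxy}vinyl]phenoxy}silane | COc1cc(O[Si](C(C)C)(C(C)C)C(C)C)ccc1/C=C/O[C@@H]1CCCC[C@H]1c1ccccc1
F5 | step 9 | (3R)-5-methoxy-3-[2-methoxy-4-(triisopropylsilyloxy)phenyl]-6-(3-methylbut-2-en-1-yl)-2-{[(1R,2S)-2-phenylcyclohexyl]oxy}-7-(triisopropylsilyloxy)chroman | COc1cc(O[Si](C(C)C)(C(C)C)C(C)C)ccc1[C@@H]1C(O[C@@H]2CCCC[C@H]2c2ccccc2)Oc2cc(O[Si](C(C)C)(C(C)C)C(C)C)c(CC=C(C)C)c(OC)c2C1
F6 | step 4 | 5-methoxy-4-(3-methylbut-2-en-1-yl)benzene-1,3-diol | COc1cc(O)cc(O)c1CC=C(C)C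
F7 | step 4 | [3-hydroxy-5-methoxy-4-(3-methylbut-2-en-1-yl)phenoxy]methyl pivalate | COc1cc(OCOC(=O)C(C)(C)C)cc(O)c1CC=C(C)C
F8 | step 8 | (1S,2R)-1-{[(E)-1,2-dichlorovinyl]oxy}-2-phenylcyclohexane | Cl/C=C(/Cl)O[C@H]1CCCC[C@@H]1c1ccccc1
F9 | step 8 | (1S,2R)-1-(ethynyloxy)-2-phenylcyclohexane | C#CO[C@H]1CCCC[C@@H]1c1ccccc1
F10 | step 8 | 1-iodo-2-methoxy-4-(triisopropylsilyloxy)benzene | COc1cc(O[Si](C(C)C)(C(C)C)C(C)C)ccc1I
F11 | step 8 | triisopropyl{3-methoxy-4-[2-{[(1S,2R)-2-phenylcyclohexyl]oxy}ethynyl]phenoxy}silane | COc1cc(O[Si](C(C)C)(C(C)C)C(C)C)ccc1C#CO[C@H]1CCCC[C@@H]1c1ccccc1
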